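In this stirred vessel the starting material has two exits. It binds partner and drains through the adduct to side product, or it pairs with itself to homo dimer.

| setting | Wednesday's | Tuesday's | Thursday's | Friday's | south-east | east | west | south |
|---|---|---|---|---|---|---|---|---|
| starting material | 0.080 M | 0.11 M | 0.18 M | 0.080 M | 0.080 M | 0.080 M | 0.080 M (fed, over 25 min) | 0.080 M |
| partner | 0.16 M | 0.16 M | 0.16 M | 0.32 M | 0.160 M (fed, over 25 min) | 0.160 M (in portions, 5, over 25 min) | 0.160 M | 0.160 M |
| remark | run made earlier | run made earlier | run made earlier | run made earlier | all else is in the flask from the start; the feed brings no volume worth counting | first portion at the start, last at 25 min | all else is in the flask from the start; the feed brings no volume worth counting | everything together at the start |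
| time |  |  |  |  | 30 min | 30 min | 30 min | 30 min |

| run | time / min | side product / % | target / % |
|---|---|---|---|
| Wednesday's | 2.50 | 24.8 | 5.3 |
| Wednesday's | 6.00 | 40.3 | 2.2 |
| Wednesday's | 12.0 | 50.0 | 0.3 |
| Wednesday's | 20.0 | 54.2 | 0 |
| Tuesday's | 2.50 | 22.5 | 3.3 |
| Tuesday's | 6.00 | 34.4 | 1.0 |
| Tuesday's | 12.0 | 41.2 | 0.4 |
| Tuesday's | 30.0 | 46.1 | 1.4 |
| Thursday's | 2.50 | 16.6 | 2.9 |
| Thursday's | 6.00 | 26.3 | 0.9 |
| Thursday's | 12.0 | 29.9 | 0 |
| Thursday's | 30.0 | 34.0 | 0.1 |
| Friday's | 4.00 | 50.6 | 4.4 |
| Friday's | 10.0 | 71.4 | 1.0 |
| Friday's | 20.0 | 76.9 | 0 |
| Friday's | 30.0 | 78.1 | 0 |

(each reading ± 0.5 percentage points)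

- a species is counted by the starting material in it: one homo dimer counts as two
- reactions considered so far: starting material + partner <-> adduct; adduct <-> target; 2 starting material -> homo dimer; adduct -> side product

- which flask leads in amount of side product, in percent of the starting material charged ("all alike" within 1.5 percentage points) (south-east / east / west / south / all alike)
- how much side product is there at the end, in percent of the starting material charged: south-east
- how much side product is there at the end, in percent of the starting material charged: east
- how much side product is there at the end, in percent of the starting material charged: west
- how much side product is there at the end, in percent of the starting material charged: south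

I take the first exit, at fixed [partner], as first order in the pool of starting material, adduct and target, a pseudo-first-order drain, and the second as second order in that pool. Let m be the pool level at which both run equal. Integrating the two rates from a charge C down to nothing gives the side product share: (m/C) ln(1 + C/m).

Wednesday's last reading is 54.2%. I try 0.0400 M, which is half the charge. It gives 54.9%, so I take this as the crossover level. South repeats Wednesday. Scaled with [partner], m gives Friday 69.3%, and the reading is higher, at 78.1%.

Wednesday's first two side product readings, taken against the last one, give a drain of about 0.214 min⁻¹. Its time, 4.67 min, is shorter than the feed, so west's pool levels at feed over drain: 0.0150 M. By my reckoning a level pool sends m/(m + [pool]) of the feed to side product, here 72.8% once drained.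

Turn it round. For south to beat west, west's pool must reach 0.0328 M. My estimate stands at about half of that, so I expect more side product in west than in south.

The forecast names west, with “Partner-starved flasks lose starting material to dimer within minutes”. It gives west 72% (55% to 86%), south 55%, east 21% and south-east 9%.

The flasks give west 69.4%, south 55.0%, east 20.6% and south-east 14.9%, so west leads. South-east stands 5.9 percentage points above the forecast.

    starting material + partner ⇌ adduct, settled at all times (K = 4.70 M⁻¹)
    adduct ⇌ target (K = 0.310, k = 0.230 s⁻¹)
    2 starting material → homo dimer (k = 0.0980 M⁻¹ s⁻¹)
    adduct → side product (k = 0.00770 s⁻¹)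

After 300 min, west stands at 76.5%. West's pool at 15.0 min is 0.0147 M, and m turns that into a side product share of 73.1%.

A neighbour of west holds 0.64 M of partner. Scaled with [partner], m becomes 0.160 M, and with the same pool the share is 91.4%. The computed result for that neighbour is 94.6%.

The readings were generated by integration for substances that don't exist, noise included.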